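A small charge of 0.0020 M substrate and 2.10 mM partner stood in your question, and you asked me for a quick number. The problem stood as follows.

common to all: substrate 0.0020 M
- ash: partner 2.10 mM; a single well-mixed tank run continuously and read at steady state, 90.0 s in it on average
- maple: partner 2.10 mM; one stirred flow tank at steady state, fed with the mixture as stated, mean residence time 30 s
- cedar: partner 2.10 mM; everything together in a closed stirred flask, run for 30 s; time 30 s
- alder: partner 2.10 mM (fed, over 15.0 s); all but partner at the start; partner goes in evenly over 15.0 s, the run ends at 30 s; time 30 s

    substrate + partner → mono adduct (k1 = 540 M⁻¹ s⁻¹)
    partner + mono adduct → double product (k2 = 570 M⁻¹ s⁻¹)
    partner + double product → triple product (k3 = 840 M⁻¹ s⁻¹)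
    partner + mono adduct → over-reaction product (k4 = 110 M⁻¹ s⁻¹)
    2 substrate → homo dimer (k5 = 17 M⁻¹ s⁻¹)

* order of the set-ups by the share of mono adduct in all that became mono adduct or double product or triple product or over-reaction product, at the outlet or at the end, highest first (ash / maple / cedar / alder)
* share of mono adduct in all that became mono adduct or double product or triple product or over-reaction product, at the outlet or at the end, ash
* share of mono adduct in all that became mono adduct or double product or triple product or over-reaction product, at the outlet or at the end, maple
* share of mono adduct in all that became mono adduct or double product or triple product or over-reaction product, at the outlet or at the end, cedar
* share of mono adduct in all that became mono adduct or double product or triple product or over-reaction product, at the outlet or at the end, alder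

- in percentages every species weighs as the substrate in it: one homo dimer counts as two
- for a step with 2 of a species take k times the square, and two of it per event
- the stated concentrations are those of everything mixed, before any reaction; amounts are the same in each set-up
- the feed brings no volume worth counting
- run time (cedar): 30 s

I began with a law for the tanks. In a steady tank with mean stay τ, mono adduct is made at the rate of the first step and leaves by the outlet or by its two partner steps. I added the constants of those steps into one loss constant of mono adduct, kM = 680 M⁻¹ s⁻¹. At the steady c(partner) of a tank, this is a pseudo-first-order loss. Mono adduct's share of what the first step made is therefore one over the sum of one and kM c(partner) τ.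

My number is for cedar, the closed flask. There substrate and mono adduct meet the same c(partner), which cancels from their ratio and leaves the selectivity factor 1.26. With x the fraction of substrate left, mono adduct as a fraction of the charge is x minus x to the power of that factor, all over the factor less one. I treated triple product and homo dimer as small and left them out, and I assumed the partner charge consumed. A substrate taken then costs one partner as mono adduct and two beyond it. Guessing a share of 0.5 gave 70.0% of substrate taken and a share of 44.3%. That share gave 67.4% taken and 47.0% for cedar.

The forecast gave the order cedar > alder > maple > ash, with 27.4% for ash, 33.8% for maple, 50% for cedar and 37% for alder, holding that “the stirred tanks hold mono in contact with partner”. My cedar figure lay below the forecast's, and I reckoned no figure for the other set-ups.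

The simulation gave cedar > alder > maple > ash, with 27.5% for ash, 33.8% for maple, 49.8% for cedar and 37.3% for alder.

Ash stands below cedar in part because of the path from 2 substrate to homo dimer: with that path struck out, the gap of 22 percentage points narrows to 11 points, and the order of the set-ups turns. Turned round, the law cancels partner: c(mono adduct) over c(substrate) equals one minus the share, times 540 M⁻¹ s⁻¹ over kM. In maple, the share of 33.8% and the substrate reading of 6.26 × 10⁻⁴ M give 16.5% of the charge as mono adduct, and the maple tank held 16.5%.

The numbers of this flask are assumed.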